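**Retrosynthetic overview**
- C3 stereocentre: set on the complete skeleton by ruthenium-catalysed asymmetric transfer hydrogenation of the isoflavone with dynamic kinetic resolution (cis-(3R,4R) alcohol), then reoxidation at C4 and desilylation.
- C8 prenyl group: aromatic Claisen shift of a 7-O-(1,1-dimethylallyl) ether at the achiral chromone stage, where bond fixation of the benzopyranone sends the allyl unit to C8.
- Dimethylchroman: the pyran ring is closed by a gold-catalysed 6-endo-dig hydroarylation of a 4'-O-C(CH3)2-C≡CH ether, which forms the bond from chroman C4 (the later benzylic CH2) to chroman C4a (arene carbon); the ring is carried one oxidation level high (2H-chromene) and then saturated.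
- Enabling feature: ring B is a para-substituted aryl ether, so the ether oxygen O1 on chroman C8a activates two homotopic ortho carbons, and chroman C2 is a fully substituted gem-dimethyl carbon; the tether O1-C2(CH3)2-C≡CH can therefore only close from C4a onto its terminal carbon C4.
- Ring order: rings A, C and the ring-B arene are bought as daidzein; the only ring built is the chroman pyran ring (step 3); both C5 units come from the same chloride.

Key step: step 3

Remark: daidzein (1) is taken as a commercial isoflavone; isoflavone locants are used for rings A and C and "chroman C…" locants for the dimethylchroman; benzyl bromide, the silyl chloride and inorganic reagents are treated as reagents and carry no compound number.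

**Step 1**
Reactants: 1 daidzein (7-hydroxy-3-(4-hydroxyphenyl)-4H-chromen-4-one)
Product: 2 7-(benzyloxy)-3-(4-hydroxyphenyl)-4H-chromen-4-one
Conditions: BnBr (1.05 equiv), K2CO3 (1.1 equiv), DMF, rt
Reagents that add atoms: benzyl bromide, BrCc1ccccc1
Why: Williamson etherification under acidity control, because the 7-OH (para to the pyranone carbonyl) is clearly more acidic than the 4'-OH and is the phenol that one equivalent of base and halide should alkylate.

**Step 2**
Reactants: 2 7-(benzyloxy)-3-(4-hydroxyphenyl)-4H-chromen-4-one; 3 3-chloro-3-methylbut-1-yne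
Product: 4 7-(benzyloxy)-3-[4-(2-methylbut-3-yn-2-yloxy)phenyl]-4H-chromen-4-one
Conditions: K2CO3, KI (cat.), CuI (5 mol%), DMF, 60 °C
Reagents that add atoms: 3-chloro-3-methylbut-1-yne, CC(C)(Cl)C#C
Why: Copper-catalysed propargylic etherification of a phenol by a tertiary propargylic chloride alkylates the only free OH and installs chroman O1-C2(CH3)2 together with the two carbons that become C3 and C4.

**Step 3**
Reactants: 4 7-(benzyloxy)-3-[4-(2-methylbut-3-yn-2-yloxy)phenyl]-4H-chromen-4-one
Product: 5 7-(benzyloxy)-3-(2,2-dimethyl-2H-chromen-6-yl)-4H-chromen-4-one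
Conditions: Ph3PAuNTf2 (2 mol%), CH2Cl2, rt
Reagents that add atoms: none
Why: The cationic monovalent gold catalyst π-activates the terminal alkyne, the ring-B carbon ortho to the ether oxygen (future chroman C4a) attacks the terminal alkyne carbon (future chroman C4) anti to gold in a Friedel–Crafts sense, and proton loss from the Wheland intermediate followed by protodeauration of the vinylgold species releases the 2H-chromene. The closest known reaction type is the gold-catalysed intramolecular hydroarylation of aryl 1,1-dimethylpropargyl ethers to 2,2-dimethyl-2H-chromenes. The only ring closed is the pyran ring of the chroman, by 6-endo-dig closure, and no stereocentre is created. The step needs endo over 5-exo regioselectivity, a single site on ring B, and chemoselectivity against the chromone and the benzyl ether. Endo attack at the unhindered terminal carbon avoids a strained exocyclic vinyl cation, the para-substituted ring B offers two homotopic ortho carbons activated by O1, and the gem-dimethyl carbon (no propargylic hydrogen, Thorpe–Ingold compression) holds the alkyne over that carbon. Ring A carries no alkyne and its oxygen is capped as the benzyl ether, so nothing else in 4 should react.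

**Step 4**
Reactants: 5 7-(benzyloxy)-3-(2,2-dimethyl-2H-chromen-6-yl)-4H-chromen-4-one
Product: 6 3-(2,2-dimethylchroman-6-yl)-7-hydroxy-4H-chromen-4-one
Conditions: H2 (1 atm), 10% Pd/C, EtOAc–MeOH, rt
Reagents that add atoms: none
Why: Heterogeneous catalytic hydrogenation should saturate the styrenic C3=C4 bond of the chromene (bringing the chroman to its final oxidation level) and hydrogenolyse the benzyl ether in the same operation, while the vinylogous-ester C2=C3 bond of the chromone is reduced far more slowly; no stereocentre is formed.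

**Step 5**
Reactants: 6 3-(2,2-dimethylchroman-6-yl)-7-hydroxy-4H-chromen-4-one; 3 3-chloro-3-methylbut-1-yne
Product: 7 3-(2,2-dimethylchroman-6-yl)-7-(2-methylbut-3-yn-2-yloxy)-4H-chromen-4-one
Conditions: K2CO3, KI (cat.), CuI (5 mol%), DMF, 60 °C
Reagents that add atoms: 3-chloro-3-methylbut-1-yne, CC(C)(Cl)C#C
Why: The same copper-catalysed propargylic etherification as in step 2, now on the acidic 7-OH, which is the only phenol present.

**Step 6**
Reactants: 7 3-(2,2-dimethylchroman-6-yl)-7-(2-methylbut-3-yn-2-yloxy)-4H-chromen-4-one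
Product: 8 3-(2,2-dimethylchroman-6-yl)-7-(2-methylbut-3-en-2-yloxy)-4H-chromen-4-one
Conditions: H2 (1 atm), 5% Pd/CaCO3 poisoned with Pb(OAc)2, quinoline, EtOAc, rt
Reagents that add atoms: none
Why: Lindlar semihydrogenation should stop at the terminal vinyl group because the poisoned palladium catalyst reduces neither the alkene nor the chromone at a useful rate.

**Step 7**
Reactants: 8 3-(2,2-dimethylchroman-6-yl)-7-(2-methylbut-3-en-2-yloxy)-4H-chromen-4-one
Product: 10 3-(2,2-dimethylchroman-6-yl)-7-hydroxy-8-(3-methylbut-2-en-1-yl)-4H-chromen-4-one, via ortho-dienone 9 (not isolated)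
Conditions: PhNEt2, 130 °C
Reagents that add atoms: none
Why: Aromatic Claisen rearrangement ([3,3]-sigmatropic shift through a chair-like transition state) should deliver the unsubstituted allyl terminus to C8, the ortho carbon favoured by the higher C7–C8 bond order of the benzopyranone, and tautomerisation of dienone 9 restores ring A with a free 7-OH while the amine solvent suppresses acid-catalysed closure of the ortho-prenylphenol.

**Step 8**
Reactants: 10 3-(2,2-dimethylchroman-6-yl)-7-hydroxy-8-(3-methylbut-2-en-1-yl)-4H-chromen-4-one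
Product: 11 3-(2,2-dimethylchroman-6-yl)-8-(3-methylbut-2-en-1-yl)-7-(triisopropylsilyloxy)-4H-chromen-4-one
Conditions: TIPSCl, imidazole, DMF, rt
Reagents that add atoms: chlorotri(propan-2-yl)silane, CC(C)[Si](Cl)(C(C)C)C(C)C
Why: Silyl ether formation masks the acidic 7-OH, which as its phenoxide would deactivate the C4 carbonyl in step 9, with a bulky group that can later be removed by fluoride without acid that would add O7 to the prenyl group.

**Step 9**
Reactants: 11 3-(2,2-dimethylchroman-6-yl)-8-(3-methylbut-2-en-1-yl)-7-(triisopropylsilyloxy)-4H-chromen-4-one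
Product: 13 (3R,4R)-3-(2,2-dimethylchroman-6-yl)-8-(3-methylbut-2-en-1-yl)-7-(triisopropylsilyloxy)chroman-4-ol (3,4-cis), via racemic isoflavanone 12 (not isolated)
Conditions: RuCl[(R,R)-TsDPEN](p-cymene) (3 mol%), HCO2H/Et3N (1:5), EtOAc, 40 °C
Reagents that add atoms: none
Why: Noyori-type asymmetric transfer hydrogenation with dynamic kinetic resolution, in which conjugate hydride transfer gives racemic ketone 12 whose C3 epimerises rapidly in the amine-rich medium and the (R,R)-catalyst reduces the C4 carbonyl of the (3R)-epimer only, from the face anti to the 3-aryl group, so that C4 (R) is set by the catalyst and C3 (R) by the cis-selective resolution.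

**Step 10**
Reactants: 13 (3R,4R)-3-(2,2-dimethylchroman-6-yl)-8-(3-methylbut-2-en-1-yl)-7-(triisopropylsilyloxy)chroman-4-ol
Product: 14 (3R)-3-(2,2-dimethylchroman-6-yl)-8-(3-methylbut-2-en-1-yl)-7-(triisopropylsilyloxy)chroman-4-one
Conditions: Dess–Martin periodinane, NaHCO3, CH2Cl2, 0 °C to rt
Reagents that add atoms: none
Why: Dess–Martin oxidation under buffered, non-basic conditions should convert the benzylic carbinol into the ketone without enolising C3, so the (3R) centre is kept and the auxiliary C4 centre is erased.

**Step 11**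
Reactants: 14 (3R)-3-(2,2-dimethylchroman-6-yl)-8-(3-methylbut-2-en-1-yl)-7-(triisopropylsilyloxy)chroman-4-one
Product: 15 (3R)-3-(2,2-dimethylchroman-6-yl)-7-hydroxy-8-(3-methylbut-2-en-1-yl)chroman-4-one (target)
Conditions: TBAF, AcOH (1:1), THF, 0 °C
Reagents that add atoms: none
Why: Fluoride-mediated desilylation buffered with acetic acid should free the 7-OH under near-neutral conditions that neither epimerise the α-aryl ketone nor add the phenol to the prenyl double bond.

**Compound list**
1 | daidzein, 7-hydroxy-3-(4-hydroxyphenyl)-4H-chromen-4-one | O=c1c(-c2ccc(O)cc2)coc2cc(O)ccc12 | starting material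
2 | 7-(benzyloxy)-3-(4-hydroxyphenyl)-4H-chromen-4-one | O=c1c(-c2ccc(O)cc2)coc2cc(OCc3ccccc3)ccc12 | intermediate
3 | 3-chloro-3-methylbut-1-yne | CC(C)(Cl)C#C | starting material
4 | 7-(benzyloxy)-3-[4-(2-methylbut-3-yn-2-yloxy)phenyl]-4H-chromen-4-one | O=c1c(-c2ccc(OC(C)(C)C#C)cc2)coc2cc(OCc3ccccc3)ccc12 | intermediate
5 | 7-(benzyloxy)-3-(2,2-dimethyl-2H-chromen-6-yl)-4H-chromen-4-one | O=c1c(-c2ccc3OC(C)(C)C=Cc3c2)coc2cc(OCc3ccccc3)ccc12 | intermediate
6 | 3-(2,2-dimethylchroman-6-yl)-7-hydroxy-4H-chromen-4-one | O=c1c(-c2ccc3OC(C)(C)CCc3c2)coc2cc(O)ccc12 | intermediate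
7 | 3-(2,2-dimethylchroman-6-yl)-7-(2-methylbut-3-yn-2-yloxy)-4H-chromen-4-one | O=c1c(-c2ccc3OC(C)(C)CCc3c2)coc2cc(OC(C)(C)C#C)ccc12 | intermediate
8 | 3-(2,2-dimethylchroman-6-yl)-7-(2-methylbut-3-en-2-yloxy)-4H-chromen-4-one | O=c1c(-c2ccc3OC(C)(C)CCc3c2)coc2cc(OC(C)(C)C=C)ccc12 | intermediate
9 | 3-(2,2-dimethylchroman-6-yl)-8-(3-methylbut-2-en-1-yl)-8H-chromene-4,7-dione (ortho-dienone, C8 unassigned) | CC(C)=CCC1C(=O)C=CC2=C1OC=C(c1ccc3c(c1)CCC(C)(C)O3)C2=O | intermediate
10 | 3-(2,2-dimethylchroman-6-yl)-7-hydroxy-8-(3-methylbut-2-en-1-yl)-4H-chromen-4-one | O=c1c(-c2ccc3OC(C)(C)CCc3c2)coc2c(CC=C(C)C)c(O)ccc12 | intermediate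
11 | 3-(2,2-dimethylchroman-6-yl)-8-(3-methylbut-2-en-1-yl)-7-(triisopropylsilyloxy)-4H-chromen-4-one | O=c1c(-c2ccc3OC(C)(C)CCc3c2)coc2c(CC=C(C)C)c(O[Si](C(C)C)(C(C)C)C(C)C)ccc12 | intermediate
12 | racemic 3-(2,2-dimethylchroman-6-yl)-8-(3-methylbut-2-en-1-yl)-7-(triisopropylsilyloxy)chroman-4-one | CC(C)=CCc1c(O[Si](C(C)C)(C(C)C)C(C)C)ccc2c1OCC(c1ccc3c(c1)CCC(C)(C)O3)C2=O | intermediate
13 | (3R,4R)-3-(2,2-dimethylchroman-6-yl)-8-(3-methylbut-2-en-1-yl)-7-(triisopropylsilyloxy)chroman-4-ol (3,4-cis) | CC(C)=CCc1c(O[Si](C(C)C)(C(C)C)C(C)C)ccc2c1OC[C@@H](c1ccc3c(c1)CCC(C)(C)O3)[C@H]2O | intermediate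
14 | (3R)-3-(2,2-dimethylchroman-6-yl)-8-(3-methylbut-2-en-1-yl)-7-(triisopropylsilyloxy)chroman-4-one | CC(C)=CCc1c(O[Si](C(C)C)(C(C)C)C(C)C)ccc2c1OC[C@@H](c1ccc3c(c1)CCC(C)(C)O3)C2=O | intermediate
15 | (3R)-3-(2,2-dimethylchroman-6-yl)-7-hydroxy-8-(3-methylbut-2-en-1-yl)chroman-4-one | CC(C)=CCc1c(O)ccc2c1OC[C@@H](c1ccc3c(c1)CCC(C)(C)O3)C2=O | target

**Totals**
Total step count: 11. Longest linear sequence: 11 steps (from daidzein 1).

**Three steps most likely to fail**

Step 9. The transfer hydrogenation may stall after the conjugate reduction, the aryl silyl ether may be lost in the formate medium, or epimerisation at C3 may be too slow for a clean resolution. The fallback separates the two reductions and uses hydrogen gas. It sets out from 11, which is reduced in conjugate fashion with L-Selectride (LiBH(s-Bu)3, THF, −78 °C) to racemic isoflavanone 12, isolated this time. Ketone 12 is then hydrogenated under base-mediated dynamic kinetic resolution with RuCl2[(S)-xylbinap][(S)-daipen], t-BuOK and H2 in i-PrOH; this is the catalyst antipode that gives (R)-carbinols from aryl alkyl ketones, and it should leave the prenyl double bond alone. The fallback comes back to the route at 13 and adds no new compound (F0).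

Step 7. The allyl unit may migrate partly to C6, or the tertiary ether may fragment to the phenol and isoprene. The fallback replaces the sigmatropic shift by halogenation and cross-coupling. It sets out from 6, which is iodinated through its phenoxide at C8, the carbon between O1 and the 7-OH (I2, NaHCO3, THF–H2O), to give 3-(2,2-dimethylchroman-6-yl)-7-hydroxy-8-iodo-4H-chromen-4-one F1. Silylation (TIPSCl, imidazole, DMF) gives 3-(2,2-dimethylchroman-6-yl)-8-iodo-7-(triisopropylsilyloxy)-4H-chromen-4-one F2. A linear-selective Negishi coupling with prenylzinc bromide (Pd(OAc)2, CPhos, THF) then installs the prenyl group, and the fallback comes back to the route at 11.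

Step 11. Fluoride may promote enolisation at C3 and erode the enantiomeric purity. The fallback removes the silyl group before the ketone exists. It sets out from 13, which is desilylated with TBAF in THF at the configurationally stable alcohol stage to give (3R,4R)-3-(2,2-dimethylchroman-6-yl)-8-(3-methylbut-2-en-1-yl)chromane-4,7-diol F3. Activated MnO2 (CH2Cl2, rt) should then oxidise only the benzylic C4 carbinol under neutral heterogeneous conditions, and the fallback comes back to the route at 15.

**Further compounds**
F0 | step 9 | none | none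
F1 | step 7 | 3-(2,2-dimethylchroman-6-yl)-7-hydroxy-8-iodo-4H-chromen-4-one | O=c1c(-c2ccc3OC(C)(C)CCc3c2)coc2c(I)c(O)ccc12
F2 | step 7 | 3-(2,2-dimethylchroman-6-yl)-8-iodo-7-(triisopropylsilyloxy)-4H-chromen-4-one | O=c1c(-c2ccc3OC(C)(C)CCc3c2)coc2c(I)c(O[Si](C(C)C)(C(C)C)C(C)C)ccc12
F3 | step 11 | (3R,4R)-3-(2,2-dimethylchroman-6-yl)-8-(3-methylbut-2-en-1-yl)chromane-4,7-diol | CC(C)=CCc1c(O)ccc2c1OC[C@@H](c1ccc3c(c1)CCC(C)(C)O3)[C@H]2O
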